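## Retrosynthetic overview

1. Feature: ring A is a hexasubstituted benzene. Its contiguous atoms C6 (2-arylethyl), C1 (CO2Me), C2 (OH) and C3 (prenyl) carry the same pattern as C6, C5, C4 and C3 of a 4-oxygenated 2-pyrone-5-carboxylate, and the remaining pair C4 (OH)/C5 (prenyl) is a masked prenyl-substituted ynol.
2. Key disconnection: bonds C3–C4 and C5–C6 of ring A are opened as a retro-(4+2) with CO2 put back, which gives a 4-acetoxy-3-prenyl-2-pyrone-5-carboxylate and a prenyl triisopropylsilyl ynol ether.
3. Pyrone: its bonds C4–C5 (C-acylation) and O1–C2 (lactonisation) lead back to the β-ketoester of acetylated phloretic acid and a prenylmalonic half-ester chloride, and the assembly is kept free of HCl to spare the prenyl alkene.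
4. Ynol ether: Kowalski ester-to-ynolate homologation of ethyl 4-methylpent-3-enoate, followed by O-silylation.
5. Ring order: ring B is bought with phloretic acid, the sacrificial pyrone ring closes in step 6, ring A is made from it in step 10, and two deprotections finish the route.

Key step: step 10

Remark: the target has no stereocentre and no E/Z-isomeric alkene. The stereocentres of 5, 10, 11, 12 and 20 are racemic and are erased on the way to 6, 13 and 21.

## Route

Step 1
Reactants: 1 phloretic acid, 3-(4-hydroxyphenyl)propanoic acid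
Product: 2 3-(4-acetoxyphenyl)propanoic acid
Conditions: Ac2O (2.5 equiv), pyridine, rt; then H2O, rt; 1 M HCl work-up
Reagents that add atoms: acetic anhydride, CC(=O)OC(C)=O
Why: Pyridine-catalysed O-acetylation caps the phenol, and the mixed anhydride that forms in parallel at the carboxyl group is hydrolysed back to the acid by the water quench.

Step 2
Reactants: 2 3-(4-acetoxyphenyl)propanoic acid; 3 potassium methyl malonate (KO2CCH2CO2Me)
Product: 6 methyl 5-(4-acetoxyphenyl)-3-oxopentanoate, via acid chloride 4 (not isolated), via acylmalonic half ester 5 (not isolated)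
Conditions: (COCl)2, cat. DMF, CH2Cl2, 0 °C → rt, concentrate; then 3, MgCl2, Et3N, MeCN, 0 °C → rt; 1 M HCl
Reagents that add atoms: oxalyl chloride, O=C(Cl)C(=O)Cl (supplies the chlorine of 4; nothing of it remains in 6)
Why: Acid chloride formation through the chloroiminium salt is followed by C-acylation of the magnesium enolate of the malonate half ester and loss of CO2 (magnesium malonate β-ketoester synthesis), and the acyl chloride is so much more electrophilic than the aryl acetate that the latter is left alone.

Step 3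
Reactants: 7 dimethyl malonate (1.5 equiv); 8 prenyl bromide
Product: 9 dimethyl 2-(3-methylbut-2-enyl)malonate
Conditions: NaH, THF, 0 °C; then 8, 0 °C → rt
Reagents that add atoms: none
Why: Malonic ester alkylation, an SN2 displacement at the primary allylic carbon by a soft enolate, with the malonate in excess to hold back dialkylation.

Step 4
Reactants: 9 dimethyl 2-(3-methylbut-2-enyl)malonate
Product: 10 2-(methoxycarbonyl)-5-methylhex-4-enoic acid (racemic)
Conditions: KOH (1.0 equiv), MeOH, 0 °C → rt; cold 1 M HCl
Reagents that add atoms: potassium hydroxide, [K+].[OH-]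
Why: Monosaponification with one equivalent of hydroxide should stop after the first ester because the carboxylate formed shields the second one by its charge, and the new stereocentre is racemic and disappears in step 6.

Step 5
Reactants: 10 2-(methoxycarbonyl)-5-methylhex-4-enoic acid; 6 methyl 5-(4-acetoxyphenyl)-3-oxopentanoate
Product: 12 dimethyl 2-[3-(4-acetoxyphenyl)propanoyl]-4-(3-methylbut-2-enyl)-3-oxopentanedioate (enol and diastereomer mixture), via half-ester acid chloride 11 (not isolated)
Conditions: 10, 1-chloro-N,N,2-trimethylprop-1-en-1-amine, CH2Cl2, 0 °C; solution added to 6, MgCl2, pyridine, CH2Cl2, 0 °C → rt; cold 1 M HCl; used crude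
Reagents that add atoms: 1-chloro-N,N,2-trimethylprop-1-en-1-amine, CC(C)=C(Cl)N(C)C (supplies the chlorine of 11; nothing of it remains in 12)
Why: The α-chloroenamine makes the acid chloride under neutral conditions without releasing HCl, so the trisubstituted alkene is not hydrochlorinated, and MgCl2/pyridine soft enolisation directs acylation of the chelated β-ketoester enolate to carbon rather than oxygen.

Step 6
Reactants: 12 dimethyl 2-[3-(4-acetoxyphenyl)propanoyl]-4-(3-methylbut-2-enyl)-3-oxopentanedioate
Product: 13 methyl 6-[2-(4-acetoxyphenyl)ethyl]-4-hydroxy-3-(3-methylbut-2-enyl)-2-oxo-2H-pyran-5-carboxylate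
Conditions: DBU (2 equiv), toluene, 80 °C; cold 1 M HCl
Reagents that add atoms: none
Why: Base-induced lactonisation of a 3,5-dioxoester is the standard entry to 4-hydroxy-2-pyrones: the enolate oxygen of the arylethyl ketone attacks the malonate ester in a 6-exo-trig addition–elimination, the acidic pyrone is held as its amidinium salt, and the all-methyl ester set makes any transesterification by released methanol degenerate.

Step 7
Reactants: 13 methyl 6-[2-(4-acetoxyphenyl)ethyl]-4-hydroxy-3-(3-methylbut-2-enyl)-2-oxo-2H-pyran-5-carboxylate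
Product: 14 methyl 4-acetoxy-6-[2-(4-acetoxyphenyl)ethyl]-3-(3-methylbut-2-enyl)-2-oxo-2H-pyran-5-carboxylate
Conditions: Ac2O (3 equiv), pyridine, CH2Cl2, 0 °C → rt; short silica plug
Reagents that add atoms: acetic anhydride, CC(=O)OC(C)=O
Why: O-acylation of the acidic 4-hydroxy group should be clean because C3 and C5 both carry carbon substituents, which leaves the usual oxygen-to-carbon acyl shift of 4-acyloxypyrones no free site, and the excess anhydride re-caps any ring B phenol bared by DBU and methanol in step 6.

Step 8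
Reactants: 15 4-methylpent-3-enoic acid
Product: 16 ethyl 4-methylpent-3-enoate
Conditions: EtI, K2CO3, DMF, rt
Reagents that add atoms: ethyl iodide, CCI
Why: SN2 O-alkylation of the carboxylate under weakly basic conditions is chosen over Fischer esterification because acid would close 15 to γ,γ-dimethylbutyrolactone and strong base would move the double bond into conjugation.

Step 9
Reactants: 16 ethyl 4-methylpent-3-enoate
Product: 19 triisopropyl(5-methylhex-4-en-1-ynyloxy)silane, via lithium dibromoenolate 17 (not isolated), via lithium ynolate 18 (not isolated)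
Conditions: CH2Br2, lithium 2,2,6,6-tetramethylpiperidide, THF, −78 °C; 16; LiN(SiMe3)2, −78 °C; n-BuLi, −78 °C → rt; i-Pr3SiCl, −78 → 0 °C; Et3N-deactivated silica
Reagents that add atoms: dibromomethane, BrCBr (one carbon, the later C5 of ring A); chlorotriisopropylsilane, CC(C)[Si](Cl)(C(C)C)C(C)C
Why: This is the Kowalski ester homologation stopped at the ynolate: LiCHBr2 adds to the ester, collapse and deprotonation give 17, bromine–lithium exchange gives a carbenoid whose prenyl-bearing CH2 group migrates to carbon to form 18, and the bulky silyl chloride silylates lithium ynolates on oxygen rather than on carbon.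

Step 10
Reactants: 14 methyl 4-acetoxy-6-[2-(4-acetoxyphenyl)ethyl]-3-(3-methylbut-2-enyl)-2-oxo-2H-pyran-5-carboxylate; 19 triisopropyl(5-methylhex-4-en-1-ynyloxy)silane
Product: 21 methyl 2-acetoxy-6-[2-(4-acetoxyphenyl)ethyl]-3,5-bis(3-methylbut-2-enyl)-4-(triisopropylsilyloxy)benzoate, via bicyclic lactone 20 (not isolated)
Conditions: 19 (2.5 equiv), o-xylene (1 M), cat. BHT, sealed tube, base-washed glass, Ar, 140 °C
Reagents that add atoms: none
Why: This is the inverse-electron-demand Diels–Alder reaction of a 2-pyrone-5-carboxylate with an ynol ether followed by cycloreversion, the established pyrone-to-benzoate conversion: the diene C3=C4–C5=C6 of 14, whose LUMO is lowered by the lactone carbonyl, the C5 ester and the only weakly donating acetoxy group, takes up the electron-rich triple bond of 19 in a concerted but strongly asynchronous (4+2) closure. Bond formation runs ahead between the prenyl-bearing alkyne carbon (the nucleophilic β-carbon of the ynol ether) and pyrone C6 (β to the ester, δ to the lactone carbonyl), and the developing ketenium carbon is captured by C3, so ring A is closed by cycloaddition as the carbocyclic six-membered ring of the 2-oxabicyclo[2.2.2]octadienone 20. At the reaction temperature 20 should expel CO2 by retro-(4+2) reaction, which makes the sequence irreversible and delivers the arene without an oxidation step. The two bridgehead stereocentres of 20 are racemic and transient and vanish on aromatisation, so no stereocontrol is needed. The one selectivity required is regiochemical (the silyloxy carbon next to C3–prenyl, the new prenyl carbon next to C6–arylethyl), and it rests on this polarity match, because the reverse orientation would pair the nucleophilic alkyne carbon with the electron-rich α-carbon C3; the trisubstituted alkenes are far poorer and bulkier dienophiles than the linear ynol ether. The weak point is steric, since both diene termini are fully substituted, which is why a slim linear dienophile, high concentration and an excess of 19 are used.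

Step 11
Reactants: 21 methyl 2-acetoxy-6-[2-(4-acetoxyphenyl)ethyl]-3,5-bis(3-methylbut-2-enyl)-4-(triisopropylsilyloxy)benzoate
Product: 22 methyl 2-hydroxy-6-[2-(4-hydroxyphenyl)ethyl]-3,5-bis(3-methylbut-2-enyl)-4-(triisopropylsilyloxy)benzoate
Conditions: K2CO3 (3 equiv), MeOH, Ar, 0 °C → rt; aq. NH4Cl
Reagents that add atoms: none
Why: Base-mediated methanolysis removes both aryl acetates, while the doubly ortho-substituted methyl benzoate can only exchange methoxide for methoxide and the silyl ether flanked by two prenyl groups is shielded (its early loss would only lead on to 23).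

Step 12
Reactants: 22 methyl 2-hydroxy-6-[2-(4-hydroxyphenyl)ethyl]-3,5-bis(3-methylbut-2-enyl)-4-(triisopropylsilyloxy)benzoate
Product: 23 methyl 2,4-dihydroxy-6-[2-(4-hydroxyphenyl)ethyl]-3,5-bis(3-methylbut-2-enyl)benzoate (CNP0133671.0)
Conditions: Bu4NF, AcOH (1:1), THF, 0 °C → rt
Reagents that add atoms: none
Why: Fluoride-induced Si–O cleavage is driven by the strong Si–F bond, the acetic acid buffer keeps the electron-rich resorcinolate from building up, and the absence of strong acid keeps the ortho-prenyl phenols from closing to chromans.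

## Compound list

1 | phloretic acid, 3-(4-hydroxyphenyl)propanoic acid | OC(=O)CCc1ccc(O)cc1 | starting material
2 | 3-(4-acetoxyphenyl)propanoic acid | CC(=O)Oc1ccc(CCC(=O)O)cc1 | intermediate
3 | potassium methyl malonate | COC(=O)CC(=O)[O-].[K+] | starting material
4 | 3-(4-acetoxyphenyl)propanoyl chloride | CC(=O)Oc1ccc(CCC(=O)Cl)cc1 | intermediate
5 | 5-(4-acetoxyphenyl)-2-(methoxycarbonyl)-3-oxopentanoic acid (racemic; magnesium salt in the flask) | COC(=O)C(C(=O)O)C(=O)CCc1ccc(OC(C)=O)cc1 | intermediate
6 | methyl 5-(4-acetoxyphenyl)-3-oxopentanoate | COC(=O)CC(=O)CCc1ccc(OC(C)=O)cc1 | intermediate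
7 | dimethyl malonate | COC(=O)CC(=O)OC | starting material
8 | prenyl bromide, 1-bromo-3-methylbut-2-ene | CC(C)=CCBr | starting material
9 | dimethyl 2-(3-methylbut-2-enyl)malonate | COC(=O)C(CC=C(C)C)C(=O)OC | intermediate
10 | 2-(methoxycarbonyl)-5-methylhex-4-enoic acid (racemic) | COC(=O)C(CC=C(C)C)C(=O)O | intermediate
11 | methyl 2-(chlorocarbonyl)-5-methylhex-4-enoate (racemic) | COC(=O)C(CC=C(C)C)C(=O)Cl | intermediate
12 | dimethyl 2-[3-(4-acetoxyphenyl)propanoyl]-4-(3-methylbut-2-enyl)-3-oxopentanedioate (enol and diastereomer mixture) | COC(=O)C(CC=C(C)C)C(=O)C(C(=O)OC)C(=O)CCc1ccc(OC(C)=O)cc1 | intermediate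
13 | methyl 6-[2-(4-acetoxyphenyl)ethyl]-4-hydroxy-3-(3-methylbut-2-enyl)-2-oxo-2H-pyran-5-carboxylate | O=C1OC(CCc2ccc(OC(C)=O)cc2)=C(C(=O)OC)C(O)=C1CC=C(C)C | intermediate
14 | methyl 4-acetoxy-6-[2-(4-acetoxyphenyl)ethyl]-3-(3-methylbut-2-enyl)-2-oxo-2H-pyran-5-carboxylate | O=C1OC(CCc2ccc(OC(C)=O)cc2)=C(C(=O)OC)C(OC(C)=O)=C1CC=C(C)C | intermediate
15 | 4-methylpent-3-enoic acid | CC(C)=CCC(=O)O | starting material
16 | ethyl 4-methylpent-3-enoate | CCOC(=O)CC=C(C)C | intermediate
17 | lithium 1,1-dibromo-5-methylhexa-1,4-dien-2-olate | CC(C)=CCC([O-])=C(Br)Br.[Li+] | intermediate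
18 | lithium 5-methylhex-4-en-1-yn-1-olate | CC(C)=CCC#C[O-].[Li+] | intermediate
19 | triisopropyl(5-methylhex-4-en-1-ynyloxy)silane | CC(C)=CCC#CO[Si](C(C)C)(C(C)C)C(C)C | intermediate
20 | methyl 8-acetoxy-1-[2-(4-acetoxyphenyl)ethyl]-4,6-bis(3-methylbut-2-enyl)-3-oxo-5-(triisopropylsilyloxy)-2-oxabicyclo[2.2.2]octa-5,7-diene-7-carboxylate (racemic) | O=C1OC2(CCc3ccc(OC(C)=O)cc3)C(C(=O)OC)=C(OC(C)=O)C1(CC=C(C)C)C(O[Si](C(C)C)(C(C)C)C(C)C)=C2CC=C(C)C | intermediate
21 | methyl 2-acetoxy-6-[2-(4-acetoxyphenyl)ethyl]-3,5-bis(3-methylbut-2-enyl)-4-(triisopropylsilyloxy)benzoate | COC(=O)c1c(OC(C)=O)c(CC=C(C)C)c(O[Si](C(C)C)(C(C)C)C(C)C)c(CC=C(C)C)c1CCc1ccc(OC(C)=O)cc1 | intermediate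
22 | methyl 2-hydroxy-6-[2-(4-hydroxyphenyl)ethyl]-3,5-bis(3-methylbut-2-enyl)-4-(triisopropylsilyloxy)benzoate | COC(=O)c1c(O)c(CC=C(C)C)c(O[Si](C(C)C)(C(C)C)C(C)C)c(CC=C(C)C)c1CCc1ccc(O)cc1 | intermediate
23 | methyl 2,4-dihydroxy-6-[2-(4-hydroxyphenyl)ethyl]-3,5-bis(3-methylbut-2-enyl)benzoate (CNP0133671.0) | COC(=O)c1c(O)c(CC=C(C)C)c(O)c(CC=C(C)C)c1CCc1ccc(O)cc1 | target

## Step count and risks

Total step count: 12.
Longest linear sequence: 8 steps (1 → 2 → 6 → 12 → 13 → 14 → 21 → 22 → 23; the branch from 7 and 8 through 9 and 10 is equally long).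

**Step 10 (most likely to fail).**
- What may go wrong: the cycloaddition may stall because both diene termini are fully substituted. Meanwhile the ynol ether may be consumed by thermal silyl migration to a silylketene or by oligomerisation. Addition–elimination at the acetoxy-bearing C4 could also compete.
- Fallback: it sets out from 6 and returns at 23. It frees the C3 terminus of the diene and brings in the C3 prenyl group afterwards.
- Pyrone: 6 is condensed with malonyl dichloride (CH2Cl2, reflux; no acid-sensitive alkene is present at this stage) to methyl 6-[2-(4-acetoxyphenyl)ethyl]-4-hydroxy-2-oxo-2H-pyran-5-carboxylate F1. Ac2O/pyridine at 0 °C without DMAP gives methyl 4-acetoxy-6-[2-(4-acetoxyphenyl)ethyl]-2-oxo-2H-pyran-5-carboxylate F2. This compound belongs to the 3-unsubstituted pyrone carboxylates, for which ynol ether cycloaddition is best established.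
- Cycloaddition: with 19 in toluene at 110 °C, F2 should pass through the bicyclic lactone F3 to methyl 2-acetoxy-6-[2-(4-acetoxyphenyl)ethyl]-5-(3-methylbut-2-enyl)-4-(triisopropylsilyloxy)benzoate F4. The only free position of its ring A is C3.
- Late prenylation: Bu4NF/AcOH frees the C4 phenol, methyl 2-acetoxy-6-[2-(4-acetoxyphenyl)ethyl]-4-hydroxy-5-(3-methylbut-2-enyl)benzoate F5. Pd(PPh3)4 and tert-butyl 2-methylbut-3-en-2-yl carbonate (THF, 0 °C) convert it into the 1,1-dimethylallyl ether, methyl 2-acetoxy-6-[2-(4-acetoxyphenyl)ethyl]-4-(2-methylbut-3-en-2-yloxy)-5-(3-methylbut-2-enyl)benzoate F6.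
- Finish: aromatic Claisen rearrangement (toluene, 110 °C) can end only at C3 and inverts the allyl unit to a normal prenyl group. This gives methyl 2-acetoxy-6-[2-(4-acetoxyphenyl)ethyl]-4-hydroxy-3,5-bis(3-methylbut-2-enyl)benzoate F7, and K2CO3/MeOH then gives 23.

**Step 9.**
- What may go wrong: dibromomethyllithium may deprotonate the doubly activated α-CH2 of the β,γ-unsaturated ester instead of adding to the carbonyl group. The excess alkyllithium may also move the skipped double bond or metalate the CH2 between alkene and alkyne.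
- Fallback: it sets out from 8 and returns at 18. It avoids the ester altogether.
- Sequence: copper-catalysed coupling of 8 with HC≡CMgBr (cat. CuBr·SMe2, THF, 0 °C → rt) gives 5-methylhex-4-en-1-yne F8. One equivalent of n-BuLi at −78 °C gives lithium 5-methylhex-4-en-1-ynide F9. Oxidation of this acetylide with LiOOt-Bu (from anhydrous t-BuOOH and LiN(SiMe3)2) gives ynolate 18, which is silylated to 19 as in step 9.

**Step 5.**
- What may go wrong: the α-branched acid chloride may lose HCl to a ketene that dimerises, the enolate may be acylated on oxygen, or the triacylmethane may be deacylated during work-up.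
- Fallback: it sets out from 9 and 6, returns at 13 and bypasses step 6 as well. It replaces the stepwise base-mediated assembly by a one-step thermal cyclocondensation of an active malonate.
- Sequence: 9 is fully saponified (KOH, aq. MeOH; cold acidification) to 2-(3-methylbut-2-enyl)malonic acid F10. DCC and 2,4,6-trichlorophenol (CH2Cl2, 0 °C) give bis(2,4,6-trichlorophenyl) 2-(3-methylbut-2-enyl)malonate F11. Heating F11 with 6 in bromobenzene at reflux should give 13 by C-acylation and O-acylation, with only the weakly acidic trichlorophenol released.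

## Further compounds

F1 | step 10 | methyl 6-[2-(4-acetoxyphenyl)ethyl]-4-hydroxy-2-oxo-2H-pyran-5-carboxylate | O=C1OC(CCc2ccc(OC(C)=O)cc2)=C(C(=O)OC)C(O)=C1
F2 | step 10 | methyl 4-acetoxy-6-[2-(4-acetoxyphenyl)ethyl]-2-oxo-2H-pyran-5-carboxylate | O=C1OC(CCc2ccc(OC(C)=O)cc2)=C(C(=O)OC)C(OC(C)=O)=C1
F3 | step 10 | methyl 8-acetoxy-1-[2-(4-acetoxyphenyl)ethyl]-6-(3-methylbut-2-enyl)-3-oxo-5-(triisopropylsilyloxy)-2-oxabicyclo[2.2.2]octa-5,7-diene-7-carboxylate (racemic, transient) | O=C1OC2(CCc3ccc(OC(C)=O)cc3)C(C(=O)OC)=C(OC(C)=O)C1C(O[Si](C(C)C)(C(C)C)C(C)C)=C2CC=C(C)C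
F4 | step 10 | methyl 2-acetoxy-6-[2-(4-acetoxyphenyl)ethyl]-5-(3-methylbut-2-enyl)-4-(triisopropylsilyloxy)benzoate | COC(=O)c1c(OC(C)=O)cc(O[Si](C(C)C)(C(C)C)C(C)C)c(CC=C(C)C)c1CCc1ccc(OC(C)=O)cc1
F5 | step 10 | methyl 2-acetoxy-6-[2-(4-acetoxyphenyl)ethyl]-4-hydroxy-5-(3-methylbut-2-enyl)benzoate | COC(=O)c1c(OC(C)=O)cc(O)c(CC=C(C)C)c1CCc1ccc(OC(C)=O)cc1
F6 | step 10 | methyl 2-acetoxy-6-[2-(4-acetoxyphenyl)ethyl]-4-(2-methylbut-3-en-2-yloxy)-5-(3-methylbut-2-enyl)benzoate | COC(=O)c1c(OC(C)=O)cc(OC(C)(C)C=C)c(CC=C(C)C)c1CCc1ccc(OC(C)=O)cc1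
F7 | step 10 | methyl 2-acetoxy-6-[2-(4-acetoxyphenyl)ethyl]-4-hydroxy-3,5-bis(3-methylbut-2-enyl)benzoate | COC(=O)c1c(OC(C)=O)c(CC=C(C)C)c(O)c(CC=C(C)C)c1CCc1ccc(OC(C)=O)cc1
F8 | step 9 | 5-methylhex-4-en-1-yne | C#CCC=C(C)C
F9 | step 9 | lithium 5-methylhex-4-en-1-ynide | [Li]C#CCC=C(C)C
F10 | step 5 | 2-(3-methylbut-2-enyl)malonic acid | OC(=O)C(CC=C(C)C)C(=O)O
F11 | step 5 | bis(2,4,6-trichlorophenyl) 2-(3-methylbut-2-enyl)malonate | CC(C)=CCC(C(=O)Oc1c(Cl)cc(Cl)cc1Cl)C(=O)Oc1c(Cl)cc(Cl)cc1Cl
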